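The product is chains of L, and I want their average length in two flasks, theta and epsilon.

    Z + X → E + L (k1 = 0.40 M⁻¹ h⁻¹)
    Z + E → L + E, rate k2*[E]*[Z] (k2 = 5.3 M⁻¹ h⁻¹)
    2 E → E2 (k3 = 3.0 M⁻¹ h⁻¹)
    X + D → X.D (k4 = 970 M⁻¹ h⁻¹)

- theta: Z 1.2 M; X 5 mol%; D 20 mM; time 8.0 h
- epsilon: Z 1.2 M; X 15 mol%; D 20 mM; time 8.0 h

- which of the two ends with the longer chains by the average number of monomer units in a chain (chains begun, living or dead) ("neither" if they lie within 10%) (theta / epsilon / neither)
- average number of monomer units in a chain (chains begun, living or dead) at the end, theta
- average number of monomer units in a chain (chains begun, living or dead) at the end, epsilon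

- where a step has two of a species, its rate is k times that concentration squared, and two are used at each turn
- the average divides the monomer in chains by the number of chains begun, living and dead together
- run time (theta): 8.0 h

The length is the monomer in L divided by the chains begun, and each chain begun costs one X. D reaches X first: at the start of epsilon, hardly any of the X consumed goes to chains. In theta, with the other concentrations held at their charge, the half-life of X against D is 2.1 min, far shorter than the 29 h of Z in the step that begins chains. So I reckon 0.0400 M in theta and 0.160 M in epsilon for the one quantity I carry, the active charge B, the X charge less the D charge.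

Now I turn the settings by hand. Raising X from theta's loading to epsilon's multiplies B by 4.00. D takes 33.3% of the X charge in theta, more than the 11.1% it takes in epsilon. Time enters through a pseudo-first-order clock for X: with Z held at its charge c, the time constant is 2.08 h, and the run lasts 3.84 of these. Z falls, so its mean is below c and the true count is lower. Twice the dilution leaves c/B as it stands but stretches the clock to 4.17 h.

The ratio c/B, the length once Z is used up and B is begun in full, is 30.0 in theta, longer than the 7.50 in epsilon. My reckoning stops there, with theta as my choice. The forecast also says theta, but it goes on to lengths of 18.7 and 8.2, not my ratios, holding that “the dead X.D makes no chains”.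

The simulation gives theta, with 18.6 in theta and 8.25 in epsilon. In theta at 8.00 h, X stands at 4.75% of its charge, so the chains begun are 0.0371 M out of B = 0.0400 M. A neighbour of epsilon charged with 6 mol% of X has B = 0.0520 M, theta's B plus the added X. It keeps 6.3% of its X, so it has begun 0.0475 M of chains, and with 64.4% of the Z in L its length is 16.3.

The constants used here are made up.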